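**Plan**

1. Locants: oxolane O1, C2 (quaternary, CH3 and the two-carbon arm), C3 (CHBr), C4, C5; Cα is the exocyclic carbon carrying Br, CH3 and CH2Cl.
2. Retrosynthesis: the arm C=C is cut first (Takai), leaving a CH2O group on C2. Then O1–C2, C3–Br and Cα–Br are cut together, which unfolds the oxolane into an (E)-alkenyl trans-epoxide. The primary C–Cl bond, the oxirane oxygen and the C3–C4 bond follow.
3. Forward: an alkenyl iodide (arm, C2, C3) and a chloro enoate (C4, C5, Cα, CH2Cl carbon) are joined at C3–C4. Reduction, epoxidation and chlorination finish the chain. The oxolane, the only ring, closes in step 8, and the arm is then turned into the E bromoalkene.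
4. Stereochemistry: both E alkenes come from syn carboalumination and an E-selective Wittig reaction. Sharpless epoxidation with D-(−)-tartrate sets C5 and Cα. Anti addition across the E alkene, on the face directed by C5, sets C2 and C3, and bromide inverts Cα.
5. Enabling feature: in the oxolane, O1 stands anti to bromine across C2–C3 (Br on C3) and across C5–Cα (Br on Cα). One oxirane oxygen bridging C5 and Cα can therefore open a bromonium ion at C2 and then leave Cα to bromide.

Key step: step 8

Assumption: the target is taken as the (2S,3R,5R) oxolane with an (R)-configured Cα, as read from the SMILES. Chloroacetaldehyde is used as its commercial aqueous solution and CrBr2 as the commercial anhydrous salt.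

**Route**

Step 1
Reactants: 1 prop-2-yn-1-ol (propargyl alcohol)
Product: 3 (E)-3-iodo-2-methylprop-2-en-1-ol, via alkenylalane 2 (not isolated)
Conditions: Me3Al (3 equiv), Cp2ZrCl2 (0.25 equiv), CH2Cl2, 0 °C → rt; then I2, THF, −30 → 0 °C
Reagents that add atoms: trimethylaluminium, C[Al](C)C; iodine, II
Why: Zirconocene-catalysed Negishi carboalumination should add methyl and aluminium syn across the alkyne with methyl on the internal carbon, and iodinolysis of the alkenyl–aluminium bond with retention should give the E iodoalkene.

Step 2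
Reactants: 3 (E)-3-iodo-2-methylprop-2-en-1-ol; 4 tert-butyl(chloro)diphenylsilane
Product: 5 tert-butyl{[(E)-3-iodo-2-methylprop-2-en-1-yl]oxy}diphenylsilane
Conditions: imidazole, DMF, rt
Reagents that add atoms: none
Why: Imidazole-mediated silylation of a primary allylic alcohol is routine and touches neither the alkene geometry nor the C–I bond.

Step 3
Reactants: 6 chloroacetaldehyde; 7 methyl 2-(triphenylphosphoranylidene)propanoate
Product: 8 methyl (E)-4-chloro-2-methylbut-2-enoate
Conditions: CH2Cl2, 0 °C → rt (6 added as 50 wt% aqueous solution)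
Reagents that add atoms: none
Why: Wittig olefination with an α-methyl ester-stabilised ylide should give the E trisubstituted enoate, because oxaphosphetane formation is reversible and the more stable trans arrangement collapses.

Step 4
Reactants: 5 tert-butyl{[(E)-3-iodo-2-methylprop-2-en-1-yl]oxy}diphenylsilane; 8 methyl (E)-4-chloro-2-methylbut-2-enoate
Product: 11 methyl (2E,5E)-7-[(tert-butyldiphenylsilyl)oxy]-2,6-dimethylhepta-2,5-dienoate, via alkenyllithium 9 (not isolated), via alkenylzinc chloride 10 (not isolated)
Conditions: t-BuLi (2.1 equiv), Et2O, −78 °C; ZnCl2, THF, −78 → 0 °C; then 8, Pd(PPh3)4 (5 mol%), THF, 0 °C → rt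
Reagents that add atoms: none
Why: Iodine–lithium exchange and transmetalation to zinc keep the alkenyl geometry, and the Negishi alkenyl–allyl coupling through a π-allylpalladium intermediate should join the alkenyl group to the unsubstituted allyl terminus, so that the enoate stays conjugated and both alkenes stay E.

Step 5
Reactants: 11 methyl (2E,5E)-7-[(tert-butyldiphenylsilyl)oxy]-2,6-dimethylhepta-2,5-dienoate
Product: 12 (2E,5E)-7-[(tert-butyldiphenylsilyl)oxy]-2,6-dimethylhepta-2,5-dien-1-ol
Conditions: iBu2AlH (2.5 equiv), CH2Cl2, −78 °C; aq. potassium sodium tartrate work-up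
Reagents that add atoms: none
Why: 1,2-Reduction of a conjugated ester by diisobutylaluminium hydride at low temperature should give the allylic alcohol without moving the skipped diene into conjugation or touching the silyl ether.

Step 6
Reactants: 12 (2E,5E)-7-[(tert-butyldiphenylsilyl)oxy]-2,6-dimethylhepta-2,5-dien-1-ol
Product: 13 [(2R,3R)-3-{(2E)-4-[(tert-butyldiphenylsilyl)oxy]-3-methylbut-2-en-1-yl}-2-methyloxiran-2-yl]methanol
Conditions: Ti(OiPr)4 (10 mol%), D-(−)-diisopropyl tartrate (12 mol%), t-BuOOH (2 equiv), 4 Å MS, CH2Cl2, −20 °C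
Reagents that add atoms: tert-butyl hydroperoxide, CC(C)(C)OO
Why: Sharpless asymmetric epoxidation needs the free allylic hydroxyl, so only that alkene should react; the D-(−)-tartrate ligand delivers oxygen to the face that gives the (2R,3R) epoxide, and the E geometry fixes the trans relationship of C5 and Cα.

Step 7
Reactants: 13 [(2R,3R)-3-{(2E)-4-[(tert-butyldiphenylsilyl)oxy]-3-methylbut-2-en-1-yl}-2-methyloxiran-2-yl]methanol
Product: 14 tert-butyl({(2E)-4-[(2R,3S)-3-(chloromethyl)-3-methyloxiran-2-yl]-2-methylbut-2-en-1-yl}oxy)diphenylsilane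
Conditions: PPh3, CCl4, NaHCO3 (cat.), reflux
Reagents that add atoms: tetrachloromethane, ClC(Cl)(Cl)Cl
Why: In this Appel chlorination chloride displaces the alkoxyphosphonium group at the primary carbon under neutral conditions, so the oxirane and both its stereocentres should stay untouched (the descriptor at Cα changes only because CH2Cl outranks the ring carbon).

Step 8
Reactants: 14 tert-butyl({(2E)-4-[(2R,3S)-3-(chloromethyl)-3-methyloxiran-2-yl]-2-methylbut-2-en-1-yl}oxy)diphenylsilane
Product: 17 tert-butyl{[(2S,3R,5R)-3-bromo-5-[(2R)-2-bromo-1-chloropropan-2-yl]-2-methyloxolan-2-yl]methoxy}diphenylsilane, via bromonium ion 15 (not isolated), via bicyclic oxonium ion 16 (not isolated)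
Conditions: NBS (1.1 equiv), Bu4NBr (2 equiv), 4 Å MS, CH2Cl2, −40 → 0 °C, dark
Reagents that add atoms: N-bromosuccinimide, O=C1CCC(=O)N1Br; tetrabutylammonium bromide, [Br-].CCCC[N+](CCCC)(CCCC)CCCC
Why: Proposed new method: NBS should transfer Br+ reversibly to the only alkene of 14, and the oxirane oxygen, one methylene away, should open bromonium ion 15 at its tertiary carbon anti to bromine, a 5-endo closure of the oxolane (both bromonium carbons lie inside the new ring) that gives the 1-oxoniabicyclo[3.1.0]hexane 16; bromide then opens 16 at the exocyclic tertiary carbon Cα with inversion. The closest known reactions are bromonium-initiated epoxide-opening cascades through bicyclic oxonium ions (there with 5-exo or 6-endo attack of the oxirane oxygen) and the 5-endo bromo- and iodoetherification of homoallylic alcohols; an oxirane oxygen attacking in the 5-endo mode is the untested part. C2 and C3 follow from anti addition across the E alkene (Br cis to the C2 methyl), Cα follows from SN2-type inversion at the former oxirane carbon, and C5 is carried over unchanged. The step needs three selectivities: oxygen attack at the tertiary alkene carbon (Markovnikov; the 4-exo alternative is strained), bromonium formation on the face that ends cis to the C5 side chain, and bromide attack at Cα and not at C5. The face is expected from a transition state that keeps the bulky silyloxymethyl group of C2 on the convex side of the forming bicycle, away from Cα and its two substituents, in line with the 3,5-cis outcome usual for 5-endo halocyclisations of homoallylic alcohols; the second opening is expected at Cα because it is the more substituted oxonium carbon and attack at C5 would enlarge the ring to an oxane.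

Step 9
Reactants: 17 tert-butyl{[(2S,3R,5R)-3-bromo-5-[(2R)-2-bromo-1-chloropropan-2-yl]-2-methyloxolan-2-yl]methoxy}diphenylsilane
Product: 18 [(2S,3R,5R)-3-bromo-5-[(2R)-2-bromo-1-chloropropan-2-yl]-2-methyloxolan-2-yl]methanol
Conditions: HF·pyridine, pyridine, THF, 0 °C → rt
Reagents that add atoms: none
Why: Fluoride cleaves the silyl ether under weakly acidic, non-basic conditions, which should spare the tertiary and secondary bromides from elimination.

Step 10
Reactants: 18 [(2S,3R,5R)-3-bromo-5-[(2R)-2-bromo-1-chloropropan-2-yl]-2-methyloxolan-2-yl]methanol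
Product: 19 (2S,3R,5R)-3-bromo-5-[(2R)-2-bromo-1-chloropropan-2-yl]-2-methyloxolane-2-carbaldehyde
Conditions: Dess–Martin periodinane, CH2Cl2, 0 °C → rt
Reagents that add atoms: none
Why: Dess–Martin oxidation of the primary alcohol runs under near-neutral conditions, and because the aldehyde has no α-hydrogen neither epimerisation nor loss of the C3 bromide through an enol is possible.

Step 11
Reactants: 19 (2S,3R,5R)-3-bromo-5-[(2R)-2-bromo-1-chloropropan-2-yl]-2-methyloxolane-2-carbaldehyde
Product: 20 (2S,3R,5R)-3-bromo-5-[(2R)-2-bromo-1-chloropropan-2-yl]-2-[(E)-2-bromoethenyl]-2-methyloxolane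
Conditions: CHBr3 (3 equiv), CrBr2 (8 equiv), THF, 0 °C → rt
Reagents that add atoms: bromoform, BrC(Br)Br
Why: In this Takai olefination the geminal dichromium species from bromoform adds to the aldehyde and eliminates to the E bromoalkene, the quaternary α-carbon reinforcing that preference, and the bromide salt of divalent chromium excludes halogen exchange to a chloroalkene.

**Compound list**

1 | prop-2-yn-1-ol (propargyl alcohol) | C#CCO | starting material
2 | alkenylalane, dimethylaluminium alkoxide of (E)-3-(dimethylalumanyl)-2-methylprop-2-en-1-ol (formed in the flask) | C/C(CO[Al](C)C)=C\[Al](C)C | intermediate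
3 | (E)-3-iodo-2-methylprop-2-en-1-ol | C/C(CO)=C\I | intermediate
4 | tert-butyl(chloro)diphenylsilane | CC(C)(C)[Si](Cl)(c1ccccc1)c1ccccc1 | starting material
5 | tert-butyl{[(E)-3-iodo-2-methylprop-2-en-1-yl]oxy}diphenylsilane | C/C(CO[Si](c1ccccc1)(c1ccccc1)C(C)(C)C)=C\I | intermediate
6 | chloroacetaldehyde | O=CCCl | starting material
7 | methyl 2-(triphenylphosphoranylidene)propanoate | COC(=O)C(C)=P(c1ccccc1)(c1ccccc1)c1ccccc1 | starting material
8 | methyl (E)-4-chloro-2-methylbut-2-enoate | COC(=O)/C(C)=C/CCl | intermediate
9 | alkenyllithium, {(E)-3-[(tert-butyldiphenylsilyl)oxy]-2-methylprop-1-en-1-yl}lithium (formed in the flask) | [Li]/C=C(\C)CO[Si](c1ccccc1)(c1ccccc1)C(C)(C)C | intermediate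
10 | alkenylzinc chloride, chloro{(E)-3-[(tert-butyldiphenylsilyl)oxy]-2-methylprop-1-en-1-yl}zinc (formed in the flask) | Cl[Zn]/C=C(\C)CO[Si](c1ccccc1)(c1ccccc1)C(C)(C)C | intermediate
11 | methyl (2E,5E)-7-[(tert-butyldiphenylsilyl)oxy]-2,6-dimethylhepta-2,5-dienoate | COC(=O)/C(C)=C/C/C=C(\C)CO[Si](c1ccccc1)(c1ccccc1)C(C)(C)C | intermediate
12 | (2E,5E)-7-[(tert-butyldiphenylsilyl)oxy]-2,6-dimethylhepta-2,5-dien-1-ol | OC/C(C)=C/C/C=C(\C)CO[Si](c1ccccc1)(c1ccccc1)C(C)(C)C | intermediate
13 | [(2R,3R)-3-{(2E)-4-[(tert-butyldiphenylsilyl)oxy]-3-methylbut-2-en-1-yl}-2-methyloxiran-2-yl]methanol | C[C@]1(CO)O[C@@H]1C/C=C(\C)CO[Si](c1ccccc1)(c1ccccc1)C(C)(C)C | intermediate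
14 | tert-butyl({(2E)-4-[(2R,3S)-3-(chloromethyl)-3-methyloxiran-2-yl]-2-methylbut-2-en-1-yl}oxy)diphenylsilane | C[C@]1(CCl)O[C@@H]1C/C=C(\C)CO[Si](c1ccccc1)(c1ccccc1)C(C)(C)C | intermediate
15 | bromonium ion of 14: Br+ bridges the two former alkene carbons (future C2 and C3) on the face that ends cis to the C5 side chain; oxirane intact (formed in the flask) | C[C@]1(CCl)O[C@@H]1C[C@H]2[Br+][C@]2(C)CO[Si](c3ccccc3)(c3ccccc3)C(C)(C)C | intermediate
16 | bicyclic oxonium ion, (2S,3R,5R,6S)-3-bromo-2-{[(tert-butyldiphenylsilyl)oxy]methyl}-6-(chloromethyl)-2,6-dimethyl-1-oxoniabicyclo[3.1.0]hexane (formed in the flask) | C[C@]1(CCl)[O+]2[C@@H]1C[C@@H](Br)[C@]2(C)CO[Si](c3ccccc3)(c3ccccc3)C(C)(C)C | intermediate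
17 | tert-butyl{[(2S,3R,5R)-3-bromo-5-[(2R)-2-bromo-1-chloropropan-2-yl]-2-methyloxolan-2-yl]methoxy}diphenylsilane | C[C@](Br)(CCl)[C@H]1C[C@@H](Br)[C@](C)(CO[Si](c2ccccc2)(c2ccccc2)C(C)(C)C)O1 | intermediate
18 | [(2S,3R,5R)-3-bromo-5-[(2R)-2-bromo-1-chloropropan-2-yl]-2-methyloxolan-2-yl]methanol | C[C@](Br)(CCl)[C@H]1C[C@@H](Br)[C@](C)(CO)O1 | intermediate
19 | (2S,3R,5R)-3-bromo-5-[(2R)-2-bromo-1-chloropropan-2-yl]-2-methyloxolane-2-carbaldehyde | C[C@](Br)(CCl)[C@H]1C[C@@H](Br)[C@](C)(C=O)O1 | intermediate
20 | (2S,3R,5R)-3-bromo-5-[(2R)-2-bromo-1-chloropropan-2-yl]-2-[(E)-2-bromoethenyl]-2-methyloxolane | C[C@](Br)(CCl)[C@H]1C[C@@H](Br)[C@](C)(/C=C/Br)O1 | target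

**Step count and risks**

Total: 11 steps. Longest linear sequence: 10 steps (1, 2, 4 to 11, from propargyl alcohol); step 3 is a one-step branch.

Most likely to fail:

1. Step 8. Bromide may capture the bromonium ion before the oxirane oxygen does (plain dibromination), the bromonium ion may form on the other alkene face, or the oxonium ion may be opened at C5 with ring enlargement. The fallback uses known chemistry and sets out from 14. Anhydrous HBr in Et2O at −40 °C should open the protonated oxirane at its tertiary carbon with inversion and give the bromohydrin (2R,3R,5E)-2-bromo-7-[(tert-butyldiphenylsilyl)oxy]-1-chloro-2,6-dimethylhept-5-en-3-ol F1, which already holds the Cα–Br bond anti to the C5 oxygen. NBS in MeCN at 0 °C should then bring about the 5-endo bromoetherification of this homoallylic alcohol, the hydroxyl attacking the tertiary bromonium carbon with the C5 side chain pseudo-equatorial. The route is rejoined at 17.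

2. Step 11. Divalent chromium may reduce the vicinal bromide/chloride pair or the bromides β to the ring oxygen (loss of halogen, ring opening) faster than it olefinates the hindered aldehyde. The fallback sets out from 19. Ohira–Bestmann homologation (dimethyl (1-diazo-2-oxopropyl)phosphonate, K2CO3, MeOH, 0 °C) should give the alkyne (2S,3R,5R)-3-bromo-5-[(2R)-2-bromo-1-chloropropan-2-yl]-2-ethynyl-2-methyloxolane F2. Syn hydrozirconation with Cp2Zr(H)Cl in THF should place zirconium on the terminal carbon and give the (E)-alkenylzirconocene chloride F3, and NBS should cleave the carbon–zirconium bond with retention. The route is rejoined at 20.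

3. Step 4. The π-allylpalladium intermediate may lose the enoate geometry or couple at its substituted terminus, and the skipped diene may slip into conjugation with the ester. The fallback sets out from 5. Iodine–lithium exchange gives alkenyllithium 9, which should open ethylene oxide (BF3·OEt2, THF, −78 °C) to the homoallylic alcohol (3E)-5-[(tert-butyldiphenylsilyl)oxy]-4-methylpent-3-en-1-ol F4. Dess–Martin oxidation should give the β,γ-unsaturated aldehyde (3E)-5-[(tert-butyldiphenylsilyl)oxy]-4-methylpent-3-enal F5, used at once in a Wittig reaction with ylide 7 in CH2Cl2. The route is rejoined at 11, and chloro ester 8 is then not needed.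

**Further compounds**

F1 | step 8 | (2R,3R,5E)-2-bromo-7-[(tert-butyldiphenylsilyl)oxy]-1-chloro-2,6-dimethylhept-5-en-3-ol | C[C@](Br)(CCl)[C@H](O)C/C=C(\C)CO[Si](c1ccccc1)(c1ccccc1)C(C)(C)C
F2 | step 11 | (2S,3R,5R)-3-bromo-5-[(2R)-2-bromo-1-chloropropan-2-yl]-2-ethynyl-2-methyloxolane | C[C@](Br)(CCl)[C@H]1C[C@@H](Br)[C@](C)(C#C)O1
F3 | step 11 | (E)-alkenylzirconocene chloride from F2, Cp2Zr(Cl) on the terminal alkene carbon | C[C@](Br)(CCl)[C@H]1C[C@@H](Br)[C@](C)(/C=C/[Zr](Cl)(C2C=CC=C2)C2C=CC=C2)O1
F4 | step 4 | (3E)-5-[(tert-butyldiphenylsilyl)oxy]-4-methylpent-3-en-1-ol | OCC/C=C(\C)CO[Si](c1ccccc1)(c1ccccc1)C(C)(C)C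
F5 | step 4 | (3E)-5-[(tert-butyldiphenylsilyl)oxy]-4-methylpent-3-enal | O=CC/C=C(\C)CO[Si](c1ccccc1)(c1ccccc1)C(C)(C)C
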